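**Plan**

1. Numbering (drimane): decalin C1–C10 with C4 = CMe2, C5 = ring-fusion CH, C10 = angular-methyl carbon, C8 = CHMe, C9 = ylidene carbon, C11 = C(Cl)Ar. The target is the trans-decalin (5S,8S,10S), with the C8 methyl cis to the angular methyl and the aryl group cis to C10 (E).
2. Retrosynthesis: cut C11–Cl (enol triflate of an aryl ketone), then C11–aryl (aryllithium + C11 aldehyde), then both rings at once at C5–C10 and C6–C7, then C1–C10 (B-alkyl Suzuki) and C8–C9 (carbomagnesiation of but-2-yn-1-ol).
3. Enabling feature: ring B (C5–C6–C7–C8–C9–C10) is a six-membered ring that can carry a C8=C9 alkene. C7=C8–C9=C10 is then a diene, C5=C6 a dienophile and C1–C4 a four-atom tether, so one iminium-catalysed intramolecular Diels–Alder reaction of an acyclic trienal closes rings A and B together.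
4. Stereochemistry: C5 and quaternary C10 (and temporary C6) come from the imidazolidinone catalyst and the endo, trans-fused transition state. C8 comes from hydroxyl-directed hydrogen delivery to the α face, anti to the angular methyl. The E chloroalkene comes from in-plane chloride capture of a linear α-aryl vinyl cation on its less hindered (C8–H) side.
5. Helpers: dioxolane (masks the enal), 6-formyl group (activates the dienophile, removed by decarbonylation), MOM ethers (removed last).

Key step: step 6

Remark: compounds 20, 22 and 23 are epimer or E/Z mixtures at an element that is erased later, so their SMILES leave that element open.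

**Step 1**
Reactants: 1 2,2-dimethylpent-4-enal; 2 (triphenylphosphoranylidene)acetaldehyde
Product: 3 (2E)-4,4-dimethylhepta-2,6-dienal
Conditions: 2 (1.1 equiv), PhMe, 80 °C
Reagents that add atoms: none
Why: Wittig olefination with a formyl-stabilised ylide is E-selective, and the non-enolisable α-quaternary aldehyde cannot self-condense.

**Step 2**
Reactants: 3 (2E)-4,4-dimethylhepta-2,6-dienal
Product: 4 2-[(1E)-3,3-dimethylhexa-1,5-dien-1-yl]-1,3-dioxolane
Conditions: ethylene glycol, PPTS (cat.), benzene, reflux, Dean–Stark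
Reagents that add atoms: ethylene glycol, OCCO
Why: Acid-catalysed acetalisation masks the enal against the borane of step 4 and keeps the dienophile switched off until the diene is in place.

**Step 3**
Reactants: 5 but-2-yn-1-ol; 6 isopropenylmagnesium bromide
Product: 8 (2Z)-3-iodo-2-(prop-1-en-2-yl)but-2-en-1-ol, via oxamagnesacycle 7 (not isolated)
Conditions: 6 (3.5 equiv), CuI (10 mol %), THF, 0 °C to reflux; then I2, THF, −40 to 0 °C
Reagents that add atoms: iodine, II
Why: In this alkoxide-directed anti-carbomagnesiation of a propargylic alcohol the isopropenyl group adds to the alkyne carbon next to CH2O and magnesium ends on the distal carbon in a five-membered chelate, so iodinolysis with retention fixes the tetrasubstituted geometry (isopropenyl cis to methyl, iodine cis to CH2OH).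

**Step 4**
Reactants: 4 2-[(1E)-3,3-dimethylhexa-1,5-dien-1-yl]-1,3-dioxolane; 8 (2Z)-3-iodo-2-(prop-1-en-2-yl)but-2-en-1-ol
Product: 10 (2Z,8E)-9-(1,3-dioxolan-2-yl)-3,7,7-trimethyl-2-(prop-1-en-2-yl)nona-2,8-dien-1-ol, via B-alkyl-9-BBN 9 (not isolated)
Conditions: 4, 9-BBN dimer, THF, 0 °C to rt; then 8, Pd(dppf)Cl2 (5 mol %), AsPh3 (10 mol %), Cs2CO3, DMF/H2O, rt to 40 °C
Reagents that add atoms: none
Why: Anti-Markovnikov hydroboration with 9-BBN selects the monosubstituted terminal alkene over the hindered disubstituted one, and the B-alkyl Suzuki–Miyaura coupling keeps the vinyl iodide geometry, which places the chain cis to CH2OH and the methyl "inside" the future diene.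

**Step 5**
Reactants: 10 (2Z,8E)-9-(1,3-dioxolan-2-yl)-3,7,7-trimethyl-2-(prop-1-en-2-yl)nona-2,8-dien-1-ol
Product: 11 (2E,8Z)-9-(hydroxymethyl)-4,4,8,10-tetramethylundeca-2,8,10-trienal
Conditions: PPTS (0.2 equiv), THF/H2O (4:1), 40 °C
Reagents that add atoms: water, O
Why: Mild acid hydrolysis of an α,β-unsaturated acetal is much faster than ionisation of the primary allylic alcohol, and the E enal is the thermodynamic geometry.

**Step 6**
Reactants: 11 (2E,8Z)-9-(hydroxymethyl)-4,4,8,10-tetramethylundeca-2,8,10-trienal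
Product: 12 (1S,4aS,8aS)-4-(hydroxymethyl)-3,4a,8,8-tetramethyl-1,2,4a,5,6,7,8,8a-octahydronaphthalene-1-carbaldehyde (6α-formyl-drim-8-en-11-ol)
Conditions: (2S,5S)-5-benzyl-2-tert-butyl-3-methylimidazolidin-4-one·HClO4 (20 mol %), MeCN/H2O (98:2), −10 °C to rt
Reagents that add atoms: none
Why: Condensation of the enal with the imidazolidinone gives an (E)-iminium ion whose lowered LUMO lets the C5=C6 π bond add across the termini C10 and C7 of the tetrasubstituted diene in an intramolecular, asynchronous but concerted [4+2] cycloaddition, and hydrolysis returns the catalyst. The closest known reaction type is the organocatalytic (iminium) type-1 intramolecular Diels–Alder reaction of (E)-2,8,10-trienals to trans-fused decalins. Ring A closes through the C5–C10 bond as a six-membered ring built from the C1–C4 tether, and ring B is the cyclohexene formed by the [4+2] event itself, with its alkene at C8=C9. The benzyl group of the (2S,5S)-catalyst shields one face of the s-trans iminium, so the diene should add to the open face of C5 and C6 (5S and, temporarily, 6S), and the endo transition state with a chair-like tether relays this to the quaternary centre C10 (10S, trans fusion, angular methyl anti to H-5). The step needs endo over exo selectivity and a reactive s-cis diene although C10 carries an inside methyl group; these are to be secured by the E dienophile, the Z geometry at C9=C10 fixed in step 3, and LUMO lowering that allows a temperature at which a [1,5]-hydrogen shift of the diene does not compete. The quaternary C4 also rules out dienamine formation.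

**Step 7**
Reactants: 12 (1S,4aS,8aS)-4-(hydroxymethyl)-3,4a,8,8-tetramethyl-1,2,4a,5,6,7,8,8a-octahydronaphthalene-1-carbaldehyde
Product: 13 [(4aS,8aS)-2,5,5,8a-tetramethyl-3,4,4a,5,6,7,8,8a-octahydronaphthalen-1-yl]methanol (drim-8-en-11-ol)
Conditions: [Rh(cod)Cl]2 (2.5 mol %), dppp (10 mol %), diglyme, 160 °C, Ar sweep
Reagents that add atoms: none
Why: Rhodium-catalysed Tsuji–Wilkinson decarbonylation (formyl C–H insertion, CO extrusion, reductive elimination) removes the activating group and leaves C6 as CH2, while the tetrasubstituted alkene and the alcohol are inert.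

**Step 8**
Reactants: 13 [(4aS,8aS)-2,5,5,8a-tetramethyl-3,4,4a,5,6,7,8,8a-octahydronaphthalen-1-yl]methanol
Product: 14 [(1S,2S,4aS,8aS)-2,5,5,8a-tetramethyldecahydronaphthalen-1-yl]methanol (8β-methyl, 9β-CH2OH)
Conditions: [Ir(cod)(PCy3)(py)]PF6 (10 mol %), H2 (1–10 bar), CH2Cl2, rt
Reagents that add atoms: none
Why: In this hydroxyl-directed hydrogenation with Crabtree's catalyst the C11 hydroxyl binds iridium and both hydrogens should be delivered syn to the α face, opposite the axial angular methyl on C10, which sets C8 (β-methyl, S) and C9.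

**Step 9**
Reactants: 14 [(1S,2S,4aS,8aS)-2,5,5,8a-tetramethyldecahydronaphthalen-1-yl]methanol
Product: 15 (1S,2S,4aS,8aS)-2,5,5,8a-tetramethyldecahydronaphthalene-1-carbaldehyde
Conditions: Dess–Martin periodinane, CH2Cl2, 0 °C to rt
Reagents that add atoms: none
Why: Dess–Martin oxidation converts the hindered primary alcohol into the aldehyde under near-neutral conditions that leave the equatorial formyl group in place.

**Step 10**
Reactants: 16 3-bromo-4-hydroxy-5-methoxybenzaldehyde (5-bromovanillin)
Product: 17 2-bromo-6-methoxybenzene-1,4-diol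
Conditions: 30% H2O2, 1 M NaOH, H2O, 0 °C to rt, Ar; then 1 M HCl
Reagents that add atoms: hydrogen peroxide, OO
Why: In the Dakin oxidation hydroperoxide adds to the aldehyde, the electron-rich aryl group migrates to oxygen and the aryl formate is hydrolysed, which gives the hydroquinone with bromine at the future attachment carbon.

**Step 11**
Reactants: 17 2-bromo-6-methoxybenzene-1,4-diol
Product: 18 1-bromo-3-methoxy-2,5-bis(methoxymethoxy)benzene
Conditions: NaH, MOMCl, DMF, 0 °C to rt
Reagents that add atoms: chloromethyl methyl ether, COCCl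
Why: Williamson-type O-alkylation of both phenoxides gives base-stable MOM ethers, and the ortho one later stabilises the aryllithium by chelation.

**Step 12**
Reactants: 18 1-bromo-3-methoxy-2,5-bis(methoxymethoxy)benzene; 15 (1S,2S,4aS,8aS)-2,5,5,8a-tetramethyldecahydronaphthalene-1-carbaldehyde
Product: 20 [3-methoxy-2,5-bis(methoxymethoxy)phenyl][(1S,2S,4aS,8aS)-2,5,5,8a-tetramethyldecahydronaphthalen-1-yl]methanol (both C11 epimers), via aryllithium 19 (not isolated)
Conditions: 18, n-BuLi, THF, −78 °C; then 15, −78 to 0 °C; H2O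
Reagents that add atoms: none
Why: Bromine–lithium exchange and 1,2-addition of the aryllithium to the aldehyde join arene and decalin, and the carbinol configuration is irrelevant because step 13 oxidises it.

**Step 13**
Reactants: 20 [3-methoxy-2,5-bis(methoxymethoxy)phenyl][(1S,2S,4aS,8aS)-2,5,5,8a-tetramethyldecahydronaphthalen-1-yl]methanol
Product: 21 [3-methoxy-2,5-bis(methoxymethoxy)phenyl][(1S,2S,4aS,8aS)-2,5,5,8a-tetramethyldecahydronaphthalen-1-yl]methanone
Conditions: Dess–Martin periodinane, CH2Cl2, rt
Reagents that add atoms: none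
Why: Dess–Martin oxidation of the benzylic alcohol gives the aryl ketone and converges both epimers.

**Step 14**
Reactants: 21 [3-methoxy-2,5-bis(methoxymethoxy)phenyl][(1S,2S,4aS,8aS)-2,5,5,8a-tetramethyldecahydronaphthalen-1-yl]methanone
Product: 23 [3-methoxy-2,5-bis(methoxymethoxy)phenyl][(2S,4aS,8aS)-2,5,5,8a-tetramethyloctahydronaphthalen-1(2H)-ylidene]methyl trifluoromethanesulfonate (E/Z mixture), via potassium enolate 22 (not isolated)
Conditions: KHMDS, THF, −78 to 0 °C; then PhNTf2, 0 °C to rt; aqueous work-up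
Reagents that add atoms: N-phenylbis(trifluoromethanesulfonimide), O=S(=O)(N(c1ccccc1)S(=O)(=O)C(F)(F)F)C(F)(F)F
Why: Deprotonation of the only α-hydrogen (axial C9–H on the α face) and O-sulfonylation of the enolate give the enol triflate, and either geometry is acceptable because step 15 is stereoconvergent.

**Step 15**
Reactants: 23 [3-methoxy-2,5-bis(methoxymethoxy)phenyl][(2S,4aS,8aS)-2,5,5,8a-tetramethyloctahydronaphthalen-1(2H)-ylidene]methyl trifluoromethanesulfonate
Product: 24 1-{(E)-chloro[(2S,4aS,8aS)-2,5,5,8a-tetramethyloctahydronaphthalen-1(2H)-ylidene]methyl}-3-methoxy-2,5-bis(methoxymethoxy)benzene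
Conditions: Et4NCl (5 equiv), 2,6-di-tert-butylpyridine (0.2 equiv), HFIP/CH2Cl2 (1:1), 25 to 45 °C
Reagents that add atoms: tetraethylammonium chloride, CC[N+](CC)(CC)CC.[Cl-]
Why: In this vinylic SN1 substitution the α-aryl vinyl triflate, helped by the ortho-alkoxy donor and by relief of allylic strain, should ionise to a linear vinyl cation whose empty orbital lies in the C8–C9–C10 plane, and chloride should enter in that plane past the equatorial C8–H and not past quaternary C10, giving the E isomer from both triflate isomers.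

**Step 16**
Reactants: 24 1-{(E)-chloro[(2S,4aS,8aS)-2,5,5,8a-tetramethyloctahydronaphthalen-1(2H)-ylidene]methyl}-3-methoxy-2,5-bis(methoxymethoxy)benzene
Product: 25 2-{(E)-chloro[(2S,4aS,8aS)-2,5,5,8a-tetramethyloctahydronaphthalen-1(2H)-ylidene]methyl}-6-methoxybenzene-1,4-diol (target)
Conditions: HCl (3 M in MeOH), MeOH/THF, 40 °C, Ar
Reagents that add atoms: none
Why: Acid-catalysed transacetalisation to methanol frees both phenols, while the aryl methyl ether, the vinyl chloride and the C8 centre (not adjacent to any cationic site) are stable.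

**Compound list**

1 | 2,2-dimethylpent-4-enal | C=CCC(C)(C)C=O | starting material
2 | (triphenylphosphoranylidene)acetaldehyde | O=CC=P(c1ccccc1)(c1ccccc1)c1ccccc1 | starting material
3 | (2E)-4,4-dimethylhepta-2,6-dienal | C=CCC(C)(C)/C=C/C=O | intermediate
4 | 2-[(1E)-3,3-dimethylhexa-1,5-dien-1-yl]-1,3-dioxolane | C=CCC(C)(C)/C=C/C1OCCO1 | intermediate
5 | but-2-yn-1-ol | CC#CCO | starting material
6 | isopropenylmagnesium bromide | C=C(C)[Mg]Br | starting material
7 | 3-methyl-4-(prop-1-en-2-yl)-2,5-dihydro-1,2-oxamagnesole (cyclic alkenylmagnesium alkoxide) | CC1=C(C(C)=C)CO[Mg]1 | intermediate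
8 | (2Z)-3-iodo-2-(prop-1-en-2-yl)but-2-en-1-ol | OC/C(C(C)=C)=C(/C)I | intermediate
9 | 9-[(5E)-6-(1,3-dioxolan-2-yl)-4,4-dimethylhex-5-en-1-yl]-9-borabicyclo[3.3.1]nonane | O1CCOC1/C=C/C(C)(C)CCCB1C2CCCC1CCC2 | intermediate
10 | (2Z,8E)-9-(1,3-dioxolan-2-yl)-3,7,7-trimethyl-2-(prop-1-en-2-yl)nona-2,8-dien-1-ol | OC/C(C(C)=C)=C(/C)CCCC(C)(C)/C=C/C1OCCO1 | intermediate
11 | (2E,8Z)-9-(hydroxymethyl)-4,4,8,10-tetramethylundeca-2,8,10-trienal | OC/C(C(C)=C)=C(/C)CCCC(C)(C)/C=C/C=O | intermediate
12 | (1S,4aS,8aS)-4-(hydroxymethyl)-3,4a,8,8-tetramethyl-1,2,4a,5,6,7,8,8a-octahydronaphthalene-1-carbaldehyde | OCC1=C(C)C[C@H](C=O)[C@H]2C(C)(C)CCC[C@]12C | intermediate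
13 | [(4aS,8aS)-2,5,5,8a-tetramethyl-3,4,4a,5,6,7,8,8a-octahydronaphthalen-1-yl]methanol | OCC1=C(C)CC[C@H]2C(C)(C)CCC[C@]12C | intermediate
14 | [(1S,2S,4aS,8aS)-2,5,5,8a-tetramethyldecahydronaphthalen-1-yl]methanol | OC[C@H]1[C@@H](C)CC[C@H]2C(C)(C)CCC[C@]12C | intermediate
15 | (1S,2S,4aS,8aS)-2,5,5,8a-tetramethyldecahydronaphthalene-1-carbaldehyde | O=C[C@H]1[C@@H](C)CC[C@H]2C(C)(C)CCC[C@]12C | intermediate
16 | 3-bromo-4-hydroxy-5-methoxybenzaldehyde | COc1cc(C=O)cc(Br)c1O | starting material
17 | 2-bromo-6-methoxybenzene-1,4-diol | COc1cc(O)cc(Br)c1O | intermediate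
18 | 1-bromo-3-methoxy-2,5-bis(methoxymethoxy)benzene | COCOc1cc(OC)c(OCOC)c(Br)c1 | intermediate
19 | [3-methoxy-2,5-bis(methoxymethoxy)phenyl]lithium | [Li]c1cc(OCOC)cc(OC)c1OCOC | intermediate
20 | [3-methoxy-2,5-bis(methoxymethoxy)phenyl][(1S,2S,4aS,8aS)-2,5,5,8a-tetramethyldecahydronaphthalen-1-yl]methanol (C11 epimers) | COc1cc(OCOC)cc(C(O)[C@H]2[C@@H](C)CC[C@H]3C(C)(C)CCC[C@]23C)c1OCOC | intermediate
21 | [3-methoxy-2,5-bis(methoxymethoxy)phenyl][(1S,2S,4aS,8aS)-2,5,5,8a-tetramethyldecahydronaphthalen-1-yl]methanone | COc1cc(OCOC)cc(C(=O)[C@H]2[C@@H](C)CC[C@H]3C(C)(C)CCC[C@]23C)c1OCOC | intermediate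
22 | potassium [3-methoxy-2,5-bis(methoxymethoxy)phenyl][(2S,4aS,8aS)-2,5,5,8a-tetramethyloctahydronaphthalen-1(2H)-ylidene]methanolate (E/Z) | COc1cc(OCOC)cc(C([O-])=C2[C@@H](C)CC[C@H]3C(C)(C)CCC[C@]23C)c1OCOC.[K+] | intermediate
23 | [3-methoxy-2,5-bis(methoxymethoxy)phenyl][(2S,4aS,8aS)-2,5,5,8a-tetramethyloctahydronaphthalen-1(2H)-ylidene]methyl trifluoromethanesulfonate (E/Z) | COc1cc(OCOC)cc(C(OS(=O)(=O)C(F)(F)F)=C2[C@@H](C)CC[C@H]3C(C)(C)CCC[C@]23C)c1OCOC | intermediate
24 | 1-{(E)-chloro[(2S,4aS,8aS)-2,5,5,8a-tetramethyloctahydronaphthalen-1(2H)-ylidene]methyl}-3-methoxy-2,5-bis(methoxymethoxy)benzene | COc1cc(OCOC)cc(/C(Cl)=C2/[C@@H](C)CC[C@H]3C(C)(C)CCC[C@]23C)c1OCOC | intermediate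
25 | 2-{(E)-chloro[(2S,4aS,8aS)-2,5,5,8a-tetramethyloctahydronaphthalen-1(2H)-ylidene]methyl}-6-methoxybenzene-1,4-diol | COc1cc(O)cc(/C(Cl)=C2/[C@@H](C)CC[C@H]3C(C)(C)CCC[C@]23C)c1O | target

**Count and risks**

Total: 16 steps. Longest linear sequence: 13 steps (1, 2, 4–9, 12–16).

Step 6. The cycloaddition may be slow because the diene, with an inside methyl on C10, reaches the s-cis form with difficulty and both bond-forming termini are hindered; endo/exo or facial selectivity may also erode. Fallback: setting out from 10, the hydroxyl is silylated (TBSCl, imidazole) to the TBS ether of 10 F1, and mild acid hydrolysis gives the silyl-protected trienal F2. F2 is cyclised at −78 to −40 °C with a triflimide-activated, proline-derived cationic oxazaborolidine (chiral Lewis-acid activation instead of iminium catalysis; antipode chosen by the formyl C–H···O model) to the silyl-protected cycloadduct F3. Decarbonylation as in step 7 gives the TBS ether of 13 F4, and TBAF returns the route at 13.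

Step 15. Ionisation of the triflate may be incomplete, the vinyl cation may be captured by solvent, or chloride may enter from both sides. Fallback: setting out from 21, dehydrative chlorination with the triphenyl phosphite–chlorine adduct and Et3N (CH2Cl2, −30 °C to rt) gives 24 together with the Z isomer of 24 F5. The isomers are separated and F5 is returned to the E/Z mixture by triplet-sensitised photoisomerisation, so the route is rejoined at 24 without the triflate.

Step 8. Hydrogen may be delivered to the β face, or the tetrasubstituted alkene may not be reduced. Fallback: setting out from 13, MnO2 oxidation gives drim-8-en-11-al F6. Copper hydride conjugate reduction (Stryker's reagent, or catalytic Cu(OAc)2/bisphosphine with a silane) adds hydride to C8 from the α face and protonation of the enolate places the formyl group equatorial, which returns the route at 15.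

**Further compounds**

F1 | step 6 | tert-butyl{[(2Z,8E)-9-(1,3-dioxolan-2-yl)-3,7,7-trimethyl-2-(prop-1-en-2-yl)nona-2,8-dien-1-yl]oxy}dimethylsilane | CC(C)(C)[Si](C)(C)OC/C(C(C)=C)=C(/C)CCCC(C)(C)/C=C/C1OCCO1
F2 | step 6 | (2E,8Z)-9-{[tert-butyl(dimethyl)silyl]oxymethyl}-4,4,8,10-tetramethylundeca-2,8,10-trienal | CC(C)(C)[Si](C)(C)OC/C(C(C)=C)=C(/C)CCCC(C)(C)/C=C/C=O
F3 | step 6 | (1S,4aS,8aS)-4-{[tert-butyl(dimethyl)silyl]oxymethyl}-3,4a,8,8-tetramethyl-1,2,4a,5,6,7,8,8a-octahydronaphthalene-1-carbaldehyde | CC(C)(C)[Si](C)(C)OCC1=C(C)C[C@H](C=O)[C@H]2C(C)(C)CCC[C@]12C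
F4 | step 6 | tert-butyl{[(4aS,8aS)-2,5,5,8a-tetramethyl-3,4,4a,5,6,7,8,8a-octahydronaphthalen-1-yl]methoxy}dimethylsilane | CC(C)(C)[Si](C)(C)OCC1=C(C)CC[C@H]2C(C)(C)CCC[C@]12C
F5 | step 15 | 1-{(Z)-chloro[(2S,4aS,8aS)-2,5,5,8a-tetramethyloctahydronaphthalen-1(2H)-ylidene]methyl}-3-methoxy-2,5-bis(methoxymethoxy)benzene | COc1cc(OCOC)cc(/C(Cl)=C2\[C@@H](C)CC[C@H]3C(C)(C)CCC[C@]23C)c1OCOC
F6 | step 8 | (4aS,8aS)-2,5,5,8a-tetramethyl-3,4,4a,5,6,7,8,8a-octahydronaphthalene-1-carbaldehyde | O=CC1=C(C)CC[C@H]2C(C)(C)CCC[C@]12C
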